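## Retrosynthetic overview

1. Target 25 ⇐ tetraol 22 by 7,13-diacetylation with the cis-9,10-diol masked as a transient boronate; 22 ⇐ allyl oxocane carbonate 17 by Z-selective enyne cross-metathesis and methanolysis.
2. Key disconnection: oxocane 17 ⇐ acyclic bis-epoxy alcohol 13 by a polyepoxide/oxonium cascade of the kind presumed for Laurencia C15 acetogenins. O9–H opens the 12,13-epoxide, the new ring oxygen opens the 6,7-epoxide, and the C10 carbamate cleaves the O–C9 bond.
3. 13 ⇐ triene 11 by hydroxyl-directed epoxidation (C6=C7) and Shi epoxidation (C12=C13).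
4. 11 ⇐ (S,S)-diepoxybutane 2 (from L-threitol ditosylate 1), opened first by an (E)-butenyl alanate (C12–C15) and then by a pentenynyl acetylide (C4–C7).
5. Ring order, all in step 8: oxolane (O–C12 bond) → 1-oxoniabicyclo[3.3.0]octane (O–C6 bond) → oxocane (loss of the O–C9 bond).

Assumption: locants C1–C15 follow the carbon chain of the target (C1 = alkyne CH, C15 = CH3); compounds 1, 3, 8, 18 and 19 are taken as cheap commercial materials; Lewis-acid promoters and catalysts are not counted as consumed reagents.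

## Route

Step 1
Reactants: 1 1,4-di-O-tosyl-L-threitol
Product: 2 (2S,3S)-1,2:3,4-diepoxybutane
Conditions: KOH, Et2O/H2O, rt
Reagents that add atoms: none
Why: Double intramolecular Williamson etherification (3-exo-tet) in which each secondary alkoxide displaces the neighbouring primary tosylate, so the two C–O stereocentres of L-threitol are untouched and become C9 and C10.

Step 2
Reactants: 3 but-1-yne; 2 (2S,3S)-1,2:3,4-diepoxybutane
Product: 6 (1S,3E)-1-[(2S)-oxiran-2-yl]hex-3-en-1-ol, via (E)-but-1-enyl(diisobutyl)alane 4 (not isolated), via lithium butenylalanate 5 (not isolated)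
Conditions: DIBAL-H, hexane, 50 °C; n-BuLi, THF, −30 °C; then 2 (3 equiv), BF3·OEt2, −78 °C
Reagents that add atoms: none
Why: Zweifel syn-hydroalumination fixes the 12E alkene, and BF3-assisted alkenylalanate opening of one terminal epoxide of C2-symmetric 2 occurs at CH2 (C11), so no stereocentre is touched and excess 2 suppresses double opening.

Step 3
Reactants: 6 (1S,3E)-1-[(2S)-oxiran-2-yl]hex-3-en-1-ol
Product: 7 (1S,3E)-1-[(2S)-oxiran-2-yl]hex-3-en-1-yl dimethylcarbamate
Conditions: LiHMDS, THF, −78 °C; Me2NCOCl, −78 → 0 °C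
Reagents that add atoms: dimethylcarbamoyl chloride, CN(C)C(Cl)=O
Why: O-carbamoylation of the lithium alkoxide with retention at C10 places on O10 the carbonyl group that later terminates the cascade; the low temperature and lithium counter-ion avoid Payne rearrangement.

Step 4
Reactants: 8 pent-1-en-4-yne; 7 (1S,3E)-1-[(2S)-oxiran-2-yl]hex-3-en-1-yl dimethylcarbamate
Product: 10 (3E,6S,7S)-7-hydroxytrideca-3,12-dien-9-yn-6-yl dimethylcarbamate, via lithium pent-4-en-1-yn-1-ide 9 (not isolated)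
Conditions: n-BuLi, THF, −78 °C; BF3·OEt2; then 7, −78 °C, 30 min
Reagents that add atoms: none
Why: Yamaguchi alkynylation at the primary epoxide carbon C8 leaves C9 untouched and frees O9–H as the only hydroxyl; excess alkynyl–BF3 ate complex at −78 °C is expected to outrun carbamate participation.

Step 5
Reactants: 10 (3E,6S,7S)-7-hydroxytrideca-3,12-dien-9-yn-6-yl dimethylcarbamate
Product: 11 (3E,6S,7S,9Z)-7-hydroxytrideca-3,9,12-trien-6-yl dimethylcarbamate
Conditions: H2 (1 atm), Lindlar catalyst, quinoline, EtOAc, rt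
Reagents that add atoms: none
Why: Lindlar semihydrogenation delivers H2 syn to the internal alkyne to give the 6Z alkene, while the E and terminal alkenes react much more slowly.

Step 6
Reactants: 11 (3E,6S,7S,9Z)-7-hydroxytrideca-3,9,12-trien-6-yl dimethylcarbamate
Product: 12 (3E,6S,7S)-7-hydroxy-8-[(2R,3S)-3-allyloxiran-2-yl]oct-3-en-6-yl dimethylcarbamate
Conditions: VO(acac)2 (5 mol %), t-BuOOH, CH2Cl2, 0 °C → rt
Reagents that add atoms: tert-butyl hydroperoxide, CC(C)(C)OO
Why: Vanadium-catalysed hydroxyl-directed epoxidation of the Z-homoallylic alkene through the Mihelich chair transition state delivers oxygen 1,3-syn to O9–H, setting the cis-(6S,7R) epoxide; the bishomoallylic E alkene and the undirected allyl group react more slowly.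

Step 7
Reactants: 12 (3E,6S,7S)-7-hydroxy-8-[(2R,3S)-3-allyloxiran-2-yl]oct-3-en-6-yl dimethylcarbamate
Product: 13 (2S,3S)-3-hydroxy-1-[(2S,3S)-3-ethyloxiran-2-yl]-4-[(2R,3S)-3-allyloxiran-2-yl]butan-2-yl dimethylcarbamate
Conditions: ent-Shi ketone (from L-sorbose, 30 mol %), Oxone, K2CO3, Bu4NHSO4, MeCN/DMM/aq. borate buffer (pH 10.5), 0 °C
Reagents that add atoms: potassium peroxymonosulfate (Oxone), [K+].[O-]S(=O)(=O)OO
Why: Shi asymmetric epoxidation (dioxirane, spiro transition state) of the only E-1,2-disubstituted alkene gives the (12S,13S) epoxide under reagent control; the monosubstituted alkene is a poor substrate.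

Step 8
Reactants: 13 (2S,3S)-3-hydroxy-1-[(2S,3S)-3-ethyloxiran-2-yl]-4-[(2R,3S)-3-allyloxiran-2-yl]butan-2-yl dimethylcarbamate
Product: 17 (2R,3R,5R,6S,8R)-2-allyl-8-[(1S)-1-hydroxypropyl]oxocane-3,5,6-triol 5,6-cyclic carbonate, via tetrahydrofuran 14 (not isolated), via bicyclic oxonium 15 (not isolated), via cyclic iminium carbonate 16 (not isolated)
Conditions: CSA (10 mol %), CH2Cl2, 0 °C; then BF3·OEt2 (3 equiv), −40 → 0 °C; aq. NaHCO3
Reagents that add atoms: water, O
Why: Proposed new method: under CSA the only free hydroxyl (O9–H) opens the 12,13-epoxide 5-exo with inversion at C12 (12R, 13S carbinol, oxolane 14); BF3 then activates the cis-6,7-epoxide, the ring oxygen attacks C6 5-endo with inversion (6R, 7R hydroxyl) to give the 1-oxoniabicyclo[3.3.0]octane 15, and the C10 carbamate carbonyl displaces the oxonium oxygen at C9 with inversion (9R, cis to 10S), which merges the two five-membered rings into the oxocane as iminium 16 that water hydrolyses to the carbonate; the closest known reactions are bromonium-induced tetrahydrofuran-to-oxocane ring expansions terminated by a neighbouring tert-butyl carbonate and BF3-promoted polyepoxide cascades terminated by N,N-dimethylcarbamates.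

Step 9
Reactants: 18 vinyl bromide; 19 ethynyltrimethylsilane
Product: 20 (but-3-en-1-yn-1-yl)trimethylsilane
Conditions: Pd(PPh3)4 (2 mol %), CuI (4 mol %), Et2NH, THF, 0 °C → rt
Reagents that add atoms: none
Why: Sonogashira coupling of a vinyl bromide with a terminal alkyne; no stereochemistry is involved.

Step 10
Reactants: 17 (2R,3R,5R,6S,8R)-2-allyl-8-[(1S)-1-hydroxypropyl]oxocane-3,5,6-triol 5,6-cyclic carbonate; 20 (but-3-en-1-yn-1-yl)trimethylsilane
Product: 21 (2R,3R,5R,6S,8R)-8-[(1S)-1-hydroxypropyl]-2-[(2Z)-5-(trimethylsilyl)pent-2-en-4-yn-1-yl]oxocane-3,5,6-triol 5,6-cyclic carbonate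
Conditions: Grubbs II (10 mol %), 20 (5 equiv), CH2Cl2, 40 °C
Reagents that add atoms: none
Why: Cross-metathesis of a terminal alkene with a silyl-capped conjugated enyne under Grubbs II is kinetically Z-selective and gives the 3Z enyne; no stereocentre is affected.

Step 11
Reactants: 21 (2R,3R,5R,6S,8R)-8-[(1S)-1-hydroxypropyl]-2-[(2Z)-5-(trimethylsilyl)pent-2-en-4-yn-1-yl]oxocane-3,5,6-triol 5,6-cyclic carbonate
Product: 22 (2R,3R,5R,6S,8R)-8-[(1S)-1-hydroxypropyl]-2-[(2Z)-pent-2-en-4-yn-1-yl]oxocane-3,5,6-triol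
Conditions: K2CO3, MeOH, rt
Reagents that add atoms: none
Why: Base-mediated methanolysis cleaves the cyclic carbonate (transesterification) and the alkynyl C–Si bond (protiodesilylation) in one operation without touching any stereocentre.

Step 12
Reactants: 22 (2R,3R,5R,6S,8R)-8-[(1S)-1-hydroxypropyl]-2-[(2Z)-pent-2-en-4-yn-1-yl]oxocane-3,5,6-triol
Product: 25 (2R,3R,5R,6S,8R)-8-[(1S)-1-acetoxypropyl]-5,6-dihydroxy-2-[(2Z)-pent-2-en-4-yn-1-yl]oxocan-3-yl acetate, via cyclic phenylboronate 23 (not isolated), via diacetylated phenylboronate 24 (not isolated)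
Conditions: PhB(OH)2 (1.1 equiv), pyridine, 4 Å MS, rt; Ac2O, DMAP (cat.), 0 °C → rt; aq. sorbitol/Na2CO3 work-up
Reagents that add atoms: acetic anhydride, CC(=O)OC(C)=O
Why: Transient boronate protection, in which phenylboronic acid ties up only the cis-1,2-diol as a five-membered boronic ester so that O7–H and O13–H alone are acetylated, and diol exchange on work-up frees the 9,10-diol.

## Compound list

1 | 1,4-di-O-tosyl-L-threitol | Cc1ccc(cc1)S(=O)(=O)OC[C@H](O)[C@@H](O)COS(=O)(=O)c1ccc(C)cc1 | starting material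
2 | (2S,3S)-1,2:3,4-diepoxybutane | C1O[C@@H]1[C@@H]1CO1 | intermediate
3 | but-1-yne | CCC#C | starting material
4 | (E)-but-1-enyl(diisobutyl)alane | CC/C=C/[Al](CC(C)C)CC(C)C | intermediate
5 | lithium (E)-but-1-enyl(butyl)diisobutylalanate | [Li+].CCCC[Al-](CC(C)C)(CC(C)C)/C=C/CC | intermediate
6 | (1S,3E)-1-[(2S)-oxiran-2-yl]hex-3-en-1-ol | C1O[C@@H]1[C@@H](O)C/C=C/CC | intermediate
7 | (1S,3E)-1-[(2S)-oxiran-2-yl]hex-3-en-1-yl dimethylcarbamate | C1O[C@@H]1[C@@H](OC(=O)N(C)C)C/C=C/CC | intermediate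
8 | pent-1-en-4-yne | C=CCC#C | starting material
9 | lithium pent-4-en-1-yn-1-ide | [Li+].[C-]#CCC=C | intermediate
10 | (3E,6S,7S)-7-hydroxytrideca-3,12-dien-9-yn-6-yl dimethylcarbamate | C=CCC#CC[C@H](O)[C@@H](OC(=O)N(C)C)C/C=C/CC | intermediate
11 | (3E,6S,7S,9Z)-7-hydroxytrideca-3,9,12-trien-6-yl dimethylcarbamate | C=CC/C=C\C[C@H](O)[C@@H](OC(=O)N(C)C)C/C=C/CC | intermediate
12 | (3E,6S,7S)-7-hydroxy-8-[(2R,3S)-3-allyloxiran-2-yl]oct-3-en-6-yl dimethylcarbamate | C=CC[C@@H]1O[C@@H]1C[C@H](O)[C@@H](OC(=O)N(C)C)C/C=C/CC | intermediate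
13 | (2S,3S)-3-hydroxy-1-[(2S,3S)-3-ethyloxiran-2-yl]-4-[(2R,3S)-3-allyloxiran-2-yl]butan-2-yl dimethylcarbamate | C=CC[C@@H]1O[C@@H]1C[C@H](O)[C@@H](OC(=O)N(C)C)C[C@@H]1O[C@H]1CC | intermediate
14 | (2S,3S,5R)-2-{[(2R,3S)-3-allyloxiran-2-yl]methyl}-5-[(1S)-1-hydroxypropyl]oxolan-3-yl dimethylcarbamate | C=CC[C@@H]1O[C@@H]1C[C@@H]2O[C@@H]([C@@H](O)CC)C[C@@H]2OC(=O)N(C)C | intermediate
15 | 1-oxoniabicyclo[3.3.0]octane trialkyloxonium ion, O bonded to C6, C9 and C12 (cation shown, counter-ion omitted) | C=CC[C@@H]1[C@H](O)C[C@@H]2[O+]1[C@@H]([C@@H](O)CC)C[C@@H]2OC(=O)N(C)C | intermediate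
16 | oxocane with cis-fused 2-(dimethyliminio)-1,3-dioxolane at C9/C10 (cation shown, counter-ion omitted) | C=CC[C@H]1O[C@@H]([C@H](CC)O)C[C@@H]2OC(=[N+](C)C)O[C@@H]2C[C@H]1O | intermediate
17 | (2R,3R,5R,6S,8R)-2-allyl-8-[(1S)-1-hydroxypropyl]oxocane-3,5,6-triol 5,6-cyclic carbonate | C=CC[C@H]1O[C@@H]([C@H](CC)O)C[C@@H]2OC(=O)O[C@@H]2C[C@H]1O | intermediate
18 | vinyl bromide | C=CBr | starting material
19 | ethynyltrimethylsilane | C#C[Si](C)(C)C | starting material
20 | (but-3-en-1-yn-1-yl)trimethylsilane | C=CC#C[Si](C)(C)C | intermediate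
21 | (2R,3R,5R,6S,8R)-8-[(1S)-1-hydroxypropyl]-2-[(2Z)-5-(trimethylsilyl)pent-2-en-4-yn-1-yl]oxocane-3,5,6-triol 5,6-cyclic carbonate | C[Si](C)(C)C#C/C=C\C[C@H]1O[C@@H]([C@H](CC)O)C[C@@H]2OC(=O)O[C@@H]2C[C@H]1O | intermediate
22 | (2R,3R,5R,6S,8R)-8-[(1S)-1-hydroxypropyl]-2-[(2Z)-pent-2-en-4-yn-1-yl]oxocane-3,5,6-triol | C#C/C=C\C[C@H]1O[C@@H]([C@H](CC)O)C[C@H](O)[C@H](O)C[C@H]1O | intermediate
23 | 5,6-O-phenylboronate of 22 | C#C/C=C\C[C@H]1O[C@@H]([C@H](CC)O)C[C@@H]2OB(c3ccccc3)O[C@@H]2C[C@H]1O | intermediate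
24 | 5,6-O-phenylboronate of 25 | C#C/C=C\C[C@H]1O[C@@H]([C@H](CC)OC(C)=O)C[C@@H]2OB(c3ccccc3)O[C@@H]2C[C@H]1OC(C)=O | intermediate
25 | (2R,3R,5R,6S,8R)-8-[(1S)-1-acetoxypropyl]-5,6-dihydroxy-2-[(2Z)-pent-2-en-4-yn-1-yl]oxocan-3-yl acetate (CNP0314743.1; 6R,7R,9R,10S,12R,13S in chain numbering) | C#C/C=C\C[C@H]1O[C@@H]([C@H](CC)OC(C)=O)C[C@H](O)[C@H](O)C[C@H]1OC(C)=O | target

## Step count and risk

Total steps: 12. Longest linear sequence: 11 steps (1 → 25 through steps 1–8 and 10–12); step 9 is a one-step side branch.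

The three steps most likely to fail are steps 4, 8 and 10.

Step 4 may fail because the carbamate carbonyl next to the BF3-activated epoxide can open it itself, or can migrate to the new C9 alkoxide. The fallback reverses the order of the two epoxide openings and sets out from diepoxide 2. Acetylide 9 with BF3·OEt2 opens 2 first to give (1S)-1-[(2S)-oxiran-2-yl]hept-6-en-3-yn-1-ol F1. Its hydroxyl is silylated (TESCl, imidazole) to the triethylsilyl ether F2. Alanate 5 then opens the remaining terminal epoxide to (3E,6S,7S)-7-(triethylsilyloxy)trideca-3,12-dien-9-yn-6-ol F3, with no carbamate yet present. O10 is carbamoylated to the silylated carbamate F4, and HF·pyridine removes the silyl group, which brings the route back at 10.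

Step 8 may fail at the 5-endo opening of the 6,7-epoxide by an ether oxygen, which can lose to fluoride opening or hydride-shift rearrangement of the BF3-activated epoxide. The fallback reverses the order of the two ring closures and sets out from 12. CSA lets the free O9–H perform the 5-endo opening at C6 (a routine 3,4-epoxy alcohol closure) to give (1S,3E)-1-[(2S,4R,5R)-5-allyl-4-hydroxyoxolan-2-yl]hex-3-en-1-yl dimethylcarbamate F5. Shi epoxidation with the ent-ketone gives (1S)-1-[(2S,4R,5R)-5-allyl-4-hydroxyoxolan-2-yl]-2-[(2S,3S)-3-ethyloxiran-2-yl]ethyl dimethylcarbamate F6. BF3·OEt2 then needs only a 5-exo opening at C12 to reach the same oxonium 15, and carbamate attack at C9 returns the route at 17. The cost is that the carbamate can now compete for C12.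

Step 10 may fail through poor Z/E control or a sluggish metathesis next to the free hydroxyls and the ring oxygen. The fallback builds the enyne by carbonyl olefination and sets out from 17. Both hydroxyls are silylated to the bis(triethylsilyl) ether F7, and ozonolysis (O3, then PPh3) gives the C4 aldehyde F8. Peterson olefination with lithiated 1,3-bis(triisopropylsilyl)propyne gives the (Z)-triisopropylsilyl enyne F9. TBAF removes all three silyl groups to give the terminal enyne diol carbonate F10, and K2CO3/MeOH brings the route back at 22.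

## Further compounds

F1 | step 4 | (1S)-1-[(2S)-oxiran-2-yl]hept-6-en-3-yn-1-ol | C=CCC#CC[C@H](O)[C@@H]1CO1
F2 | step 4 | triethylsilyl ether of F1 | C=CCC#CC[C@H](O[Si](CC)(CC)CC)[C@@H]1CO1
F3 | step 4 | (3E,6S,7S)-7-(triethylsilyloxy)trideca-3,12-dien-9-yn-6-ol | C=CCC#CC[C@H](O[Si](CC)(CC)CC)[C@@H](O)C/C=C/CC
F4 | step 4 | (3E,6S,7S)-7-(triethylsilyloxy)trideca-3,12-dien-9-yn-6-yl dimethylcarbamate | C=CCC#CC[C@H](O[Si](CC)(CC)CC)[C@@H](OC(=O)N(C)C)C/C=C/CC
F5 | step 8 | (1S,3E)-1-[(2S,4R,5R)-5-allyl-4-hydroxyoxolan-2-yl]hex-3-en-1-yl dimethylcarbamate | C=CC[C@H]1O[C@@H](C[C@H]1O)[C@@H](OC(=O)N(C)C)C/C=C/CC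
F6 | step 8 | (1S)-1-[(2S,4R,5R)-5-allyl-4-hydroxyoxolan-2-yl]-2-[(2S,3S)-3-ethyloxiran-2-yl]ethyl dimethylcarbamate | C=CC[C@H]1O[C@@H](C[C@H]1O)[C@@H](OC(=O)N(C)C)C[C@@H]1O[C@H]1CC
F7 | step 10 | bis(triethylsilyl) ether of 17 | C=CC[C@H]1O[C@@H]([C@H](CC)O[Si](CC)(CC)CC)C[C@@H]2OC(=O)O[C@@H]2C[C@H]1O[Si](CC)(CC)CC
F8 | step 10 | C4 aldehyde from ozonolysis of F7 | O=CC[C@H]1O[C@@H]([C@H](CC)O[Si](CC)(CC)CC)C[C@@H]2OC(=O)O[C@@H]2C[C@H]1O[Si](CC)(CC)CC
F9 | step 10 | (Z)-5-(triisopropylsilyl)pent-2-en-4-ynyl bis(triethylsilyl) ether carbonate | CC(C)[Si](C#C/C=C\C[C@H]1O[C@@H]([C@H](CC)O[Si](CC)(CC)CC)C[C@@H]2OC(=O)O[C@@H]2C[C@H]1O[Si](CC)(CC)CC)(C(C)C)C(C)C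
F10 | step 10 | (2R,3R,5R,6S,8R)-8-[(1S)-1-hydroxypropyl]-2-[(2Z)-pent-2-en-4-yn-1-yl]oxocane-3,5,6-triol 5,6-cyclic carbonate | C#C/C=C\C[C@H]1O[C@@H]([C@H](CC)O)C[C@@H]2OC(=O)O[C@@H]2C[C@H]1O
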